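**Retrosynthetic overview** (side-chain carbons are C1'–C32', counted from the quinone)

1. Target ⇒ 2-(chloromethyl)-3-methylnaphthoquinone + an (E)-alkenylalane (C1'–C2' bond); carboalumination of a terminal alkyne installs the 3'-methyl and the 2'E alkene. The naphthoquinone rings are bought as menadione.
2. Ring-bearing alkyne ⇐ linear all-E pentaenyne by a late, cyclase-like, enantioselective proton-initiated monocyclisation of the last two isoprene units (C26'–C31' bond). This is the only ring made, and it is formed in the second-to-last step.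
3. Linear alkyne ⇐ methyl ketone; the chain is cut at C24'–C25' (geranylbarium + allylic bromide) and at C12'–C13' (alkyl Grignard + farnesyl bromide), with one ω-oxidation in between.
4. The C7'/C11' stereodiad ⇐ one double asymmetric hydrogenation of ω-hydroxylated (E)-geranylacetone ketal.
5. Ring order: naphthoquinone (purchased) → cyclohexene (step 11) → final quinone coupling (step 12).

Assumption: the sense of induction of the two chiral catalysts is assigned by analogy (the Ir catalyst enantiomer that gives the R,R,R phytyl pattern from E-alkenes; the (R)-binaphthol-derived acid giving the ring sense of (−)-ambrox); if either proves opposite, its mirror-image ligand is used.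

**Route**

Step 1
Reactants: 1 menadione (2-methylnaphthalene-1,4-dione)
Product: 2 2-(chloromethyl)-3-methylnaphthalene-1,4-dione
Conditions: 37% aq. HCHO, HCl (g), AcOH, rt
Reagents that add atoms: formaldehyde C=O; hydrogen chloride Cl
Why: Blanc-type chloromethylation at the only free quinone C–H position; no stereocentre is involved.

Step 2
Reactants: 3 (E)-geranylacetone [(5E)-6,10-dimethylundeca-5,9-dien-2-one]
Product: 4 2-[(3E)-4,8-dimethylnona-3,7-dien-1-yl]-2-methyl-1,3-dioxolane
Conditions: HOCH2CH2OH, PPTS (cat.), toluene, reflux, Dean–Stark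
Reagents that add atoms: ethylene glycol OCCO
Why: Acid-catalysed ketalisation masks the methyl ketone as a dioxolane that survives the later oxidation, hydrogenation, Appel, Grignard and organobarium steps, and PPTS is too weak to protonate the trisubstituted alkenes.

Step 3
Reactants: 4 2-[(3E)-4,8-dimethylnona-3,7-dien-1-yl]-2-methyl-1,3-dioxolane
Product: 5 (2E,6E)-2,6-dimethyl-9-(2-methyl-1,3-dioxolan-2-yl)nona-2,6-dien-1-ol
Conditions: SeO2 (0.1 equiv), t-BuOOH (2 equiv), salicylic acid (0.1 equiv), CH2Cl2, rt, stopped at partial conversion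
Reagents that add atoms: tert-butyl hydroperoxide CC(C)(C)OO (terminal oxidant and oxygen source); selenium dioxide O=[Se]=O (catalytic oxygen carrier)
Why: Sharpless SeO2/t-BuOOH allylic oxidation (ene reaction then [2,3]-sigmatropic shift) attacks the electron-rich terminal isopropylidene and gives only the (E)-allylic alcohol at C12'.

Step 4
Reactants: 5 (2E,6E)-2,6-dimethyl-9-(2-methyl-1,3-dioxolan-2-yl)nona-2,6-dien-1-ol
Product: 6 (2S,6R)-2,6-dimethyl-9-(2-methyl-1,3-dioxolan-2-yl)nonan-1-ol
Conditions: H2 (50 bar), [Ir(cod)(L)]BArF (1 mol %; L = (S)-7-[bis(2-methylphenyl)phosphanyl]oxy-2-phenyl-6,7-dihydro-5H-cyclopenta[b]pyridine, BArF = B[3,5-(CF3)2C6H3]4), CH2Cl2, rt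
Reagents that add atoms: none
Why: Pfaltz-type iridium-catalysed asymmetric hydrogenation of trialkyl-substituted (E)-alkenes; both (E)-alkenes present the same enantioface to the catalyst, so C7' (6R here) and C11' (2S here) are set together in the natural phytyl-type sense, as in the hydrogenation of (E,E)-farnesol- and (E)-geranylacetone-type substrates.

Step 5
Reactants: 6 (2S,6R)-2,6-dimethyl-9-(2-methyl-1,3-dioxolan-2-yl)nonan-1-ol
Product: 7 2-[(4R,8S)-9-bromo-4,8-dimethylnonyl]-2-methyl-1,3-dioxolane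
Conditions: CBr4, PPh3, CH2Cl2, 0 °C
Reagents that add atoms: carbon tetrabromide BrC(Br)(Br)Br
Why: The Appel reaction converts the primary alcohol to the bromide under neutral conditions without touching the adjacent stereocentre or the dioxolane.

Step 6
Reactants: 7 2-[(4R,8S)-9-bromo-4,8-dimethylnonyl]-2-methyl-1,3-dioxolane; 8 (2E,6E)-farnesyl bromide [(2E,6E)-1-bromo-3,7,11-trimethyldodeca-2,6,10-triene]
Product: 10 2-methyl-2-[(4R,8S,11E,15E)-4,8,12,16,20-pentamethylhenicosa-11,15,19-trien-1-yl]-1,3-dioxolane, via alkylmagnesium bromide 9 (not isolated)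
Conditions: Mg, THF, 40 °C; then 8, Li2CuCl4 (3 mol %), THF, −78 → 0 °C
Reagents that add atoms: none
Why: Kochi-type Li2CuCl4-catalysed coupling of a primary alkyl Grignard reagent with a primary allylic bromide occurs at the α-carbon (SN2) with retention of the (E)-geometry and forms C12'–C13'; the stereocentres are remote and untouched.

Step 7
Reactants: 10 2-methyl-2-[(4R,8S,11E,15E)-4,8,12,16,20-pentamethylhenicosa-11,15,19-trien-1-yl]-1,3-dioxolane
Product: 11 (2E,6E,10E,14S,18R)-2,6,10,14,18-pentamethyl-21-(2-methyl-1,3-dioxolan-2-yl)henicosa-2,6,10-trien-1-ol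
Conditions: SeO2 (0.1 equiv), t-BuOOH (2 equiv), salicylic acid (0.1 equiv), CH2Cl2, 0 °C → rt, stopped at partial conversion, recycle 10
Reagents that add atoms: tert-butyl hydroperoxide CC(C)(C)OO (terminal oxidant and oxygen source); selenium dioxide O=[Se]=O (catalytic oxygen carrier)
Why: Sharpless SeO2/t-BuOOH allylic oxidation of polyprenyl chains is selective for the (E)-methyl of the terminal isopropylidene (ω-hydroxylation), giving the (E)-alcohol at C24' while the more hindered internal alkenes react more slowly.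

Step 8
Reactants: 11 (2E,6E,10E,14S,18R)-2,6,10,14,18-pentamethyl-21-(2-methyl-1,3-dioxolan-2-yl)henicosa-2,6,10-trien-1-ol
Product: 12 2-[(4R,8S,11E,15E,19E)-21-bromo-4,8,12,16,20-pentamethylhenicosa-11,15,19-trien-1-yl]-2-methyl-1,3-dioxolane
Conditions: CBr4, PPh3, CH2Cl2, −20 °C
Reagents that add atoms: carbon tetrabromide BrC(Br)(Br)Br
Why: Appel bromination of the primary allylic alcohol at low temperature gives the allylic bromide without allylic transposition or loss of (E)-geometry.

Step 9
Reactants: 12 2-[(4R,8S,11E,15E,19E)-21-bromo-4,8,12,16,20-pentamethylhenicosa-11,15,19-trien-1-yl]-2-methyl-1,3-dioxolane; 13 geranyl chloride [(2E)-1-chloro-3,7-dimethylocta-2,6-diene]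
Product: 16 (6R,10S,13E,17E,21E,25E)-6,10,14,18,22,26,30-heptamethylhentriaconta-13,17,21,25,29-pentaen-2-one, via geranylbarium chloride 14 (not isolated), via pentaenyl dioxolane 15 (not isolated)
Conditions: BaI2, lithium biphenylide (2 equiv), THF, rt; 13, −78 °C; then 12, −78 °C; then 2 M aq. HCl, THF, rt
Reagents that add atoms: water O
Why: Yamamoto–Corey allylbarium coupling: geranylbarium formed at −78 °C keeps its (E)-geometry and alkylates the allylic bromide α,α′ (C24'–C25' bond) with retention of both alkenes, and dilute acid then hydrolyses the dioxolane (acetal hydrolysis) without protonating the alkenes.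

Step 10
Reactants: 16 (6R,10S,13E,17E,21E,25E)-6,10,14,18,22,26,30-heptamethylhentriaconta-13,17,21,25,29-pentaen-2-one
Product: 18 (6R,10S,13E,17E,21E,25E)-6,10,14,18,22,26,30-heptamethylhentriaconta-13,17,21,25,29-pentaen-1-yne, via enol diethyl phosphate 17 (not isolated)
Conditions: LiN(i-Pr)2 (1.1 equiv), THF, −78 °C; ClP(O)(OEt)2; then LiN(i-Pr)2 (2.3 equiv), −78 °C → rt; H2O
Reagents that add atoms: none
Why: Negishi conversion of a methyl ketone into a terminal alkyne: kinetic enolisation at the methyl group, O-phosphorylation and E2 elimination of diethyl phosphate; the C7' and C11' centres are not α to the carbonyl and stay intact.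

Step 11
Reactants: 18 (6R,10S,13E,17E,21E,25E)-6,10,14,18,22,26,30-heptamethylhentriaconta-13,17,21,25,29-pentaen-1-yne
Product: 19 (6R,10S,13E,17E,21E)-6,10,14,18,22-pentamethyl-24-[(1S)-2,6,6-trimethylcyclohex-2-en-1-yl]tetracosa-13,17,21-trien-1-yne
Conditions: SnCl4 (2.0 equiv), (R)-2-(2-fluorobenzyloxy)-2'-hydroxy-1,1'-binaphthyl (2.2 equiv), toluene, −78 °C, 48 h; pyridine quench
Reagents that add atoms: none
Why: Proposed new method: a cyclase-like enantioselective proton-initiated cation–olefin monocyclisation with a Yamamoto Lewis acid-assisted chiral Brønsted acid, in which the bulky chiral proton goes only to the unhindered terminal isopropylidene in concert with C26'–C31' bond formation through the chair selected by the binaphthyl pocket (setting 1S, the sense of ring A of (−)-ambrox), and at −78 °C the tight SnCl4–binaphtholate counter-anion removes the C28' proton from the C27' cation (α-olefin) faster than the flexible chain can fold for a second ring; the closest known reaction type is the ring-A-only first stage of such acid-induced cyclisations of homo(polyprenyl)arenes and homofarnesol, not yet shown for an untethered C38 chain or for α-selective termination.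

Step 12
Reactants: 19 (6R,10S,13E,17E,21E)-6,10,14,18,22-pentamethyl-24-[(1S)-2,6,6-trimethylcyclohex-2-en-1-yl]tetracosa-13,17,21-trien-1-yne; 2 2-(chloromethyl)-3-methylnaphthalene-1,4-dione
Product: 21 2-methyl-3-[(2E,7R,11S,14E,18E,22E)-3,7,11,15,19,23-hexamethyl-25-[(1S)-2,6,6-trimethylcyclohex-2-en-1-yl]pentacosa-2,14,18,22-tetraen-1-yl]naphthalene-1,4-dione (CNP0165638.1), via alkenyl dimethylalane 20 (not isolated)
Conditions: Me3Al (2 equiv), Cp2ZrCl2 (0.1 equiv), ClCH2CH2Cl, 0 °C → rt; volatiles removed; then 2, NiCl2(PPh3)2 (3 mol %) pre-reduced with n-BuLi (6 mol %) to zerovalent nickel, THF, −20 °C → rt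
Reagents that add atoms: trimethylaluminium C[Al](C)C
Why: Negishi zirconium-catalysed syn-carboalumination of the terminal alkyne (methyl to C3', aluminium to C2', only E) followed by Lipshutz nickel-catalysed cross-coupling of the alkenylalane with the chloromethylquinone forms C1'–C2' with retention and gives the quinone directly; the other alkenes and all three stereocentres are untouched.

**Compound list**

1 | menadione (2-methylnaphthalene-1,4-dione) | CC1=CC(=O)c2ccccc2C1=O | starting material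
2 | 2-(chloromethyl)-3-methylnaphthalene-1,4-dione | CC1=C(CCl)C(=O)c2ccccc2C1=O | intermediate
3 | (E)-geranylacetone, (5E)-6,10-dimethylundeca-5,9-dien-2-one | CC(C)=CCC/C(C)=C/CCC(C)=O | starting material
4 | 2-[(3E)-4,8-dimethylnona-3,7-dien-1-yl]-2-methyl-1,3-dioxolane | CC(C)=CCC/C(C)=C/CCC1(C)OCCO1 | intermediate
5 | (2E,6E)-2,6-dimethyl-9-(2-methyl-1,3-dioxolan-2-yl)nona-2,6-dien-1-ol | OC/C(C)=C/CC/C(C)=C/CCC1(C)OCCO1 | intermediate
6 | (2S,6R)-2,6-dimethyl-9-(2-methyl-1,3-dioxolan-2-yl)nonan-1-ol | OC[C@@H](C)CCC[C@@H](C)CCCC1(C)OCCO1 | intermediate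
7 | 2-[(4R,8S)-9-bromo-4,8-dimethylnonyl]-2-methyl-1,3-dioxolane | BrC[C@@H](C)CCC[C@@H](C)CCCC1(C)OCCO1 | intermediate
8 | (2E,6E)-farnesyl bromide, (2E,6E)-1-bromo-3,7,11-trimethyldodeca-2,6,10-triene | CC(C)=CCC/C(C)=C/CC/C(C)=C/CBr | starting material
9 | [(2S,6R)-2,6-dimethyl-9-(2-methyl-1,3-dioxolan-2-yl)nonyl]magnesium bromide | Br[Mg]C[C@@H](C)CCC[C@@H](C)CCCC1(C)OCCO1 | intermediate
10 | 2-methyl-2-[(4R,8S,11E,15E)-4,8,12,16,20-pentamethylhenicosa-11,15,19-trien-1-yl]-1,3-dioxolane | CC(C)=CCC/C(C)=C/CC/C(C)=C/CC[C@@H](C)CCC[C@@H](C)CCCC1(C)OCCO1 | intermediate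
11 | (2E,6E,10E,14S,18R)-2,6,10,14,18-pentamethyl-21-(2-methyl-1,3-dioxolan-2-yl)henicosa-2,6,10-trien-1-ol | OC/C(C)=C/CC/C(C)=C/CC/C(C)=C/CC[C@@H](C)CCC[C@@H](C)CCCC1(C)OCCO1 | intermediate
12 | 2-[(4R,8S,11E,15E,19E)-21-bromo-4,8,12,16,20-pentamethylhenicosa-11,15,19-trien-1-yl]-2-methyl-1,3-dioxolane | BrC/C(C)=C/CC/C(C)=C/CC/C(C)=C/CC[C@@H](C)CCC[C@@H](C)CCCC1(C)OCCO1 | intermediate
13 | geranyl chloride, (2E)-1-chloro-3,7-dimethylocta-2,6-diene | CC(C)=CCC/C(C)=C/CCl | starting material
14 | geranylbarium chloride, [(2E)-3,7-dimethylocta-2,6-dien-1-yl]barium chloride | CC(C)=CCC/C(C)=C/C[Ba]Cl | intermediate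
15 | 2-methyl-2-[(4R,8S,11E,15E,19E,23E)-4,8,12,16,20,24,28-heptamethylnonacosa-11,15,19,23,27-pentaen-1-yl]-1,3-dioxolane | CC(C)=CCC/C(C)=C/CC/C(C)=C/CC/C(C)=C/CC/C(C)=C/CC[C@@H](C)CCC[C@@H](C)CCCC1(C)OCCO1 | intermediate
16 | (6R,10S,13E,17E,21E,25E)-6,10,14,18,22,26,30-heptamethylhentriaconta-13,17,21,25,29-pentaen-2-one | CC(C)=CCC/C(C)=C/CC/C(C)=C/CC/C(C)=C/CC/C(C)=C/CC[C@@H](C)CCC[C@@H](C)CCCC(C)=O | intermediate
17 | diethyl (6R,10S,13E,17E,21E,25E)-6,10,14,18,22,26,30-heptamethylhentriaconta-1,13,17,21,25,29-hexaen-2-yl phosphate | CC(C)=CCC/C(C)=C/CC/C(C)=C/CC/C(C)=C/CC/C(C)=C/CC[C@@H](C)CCC[C@@H](C)CCCC(=C)OP(=O)(OCC)OCC | intermediate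
18 | (6R,10S,13E,17E,21E,25E)-6,10,14,18,22,26,30-heptamethylhentriaconta-13,17,21,25,29-pentaen-1-yne | CC(C)=CCC/C(C)=C/CC/C(C)=C/CC/C(C)=C/CC/C(C)=C/CC[C@@H](C)CCC[C@@H](C)CCCC#C | intermediate
19 | (6R,10S,13E,17E,21E)-6,10,14,18,22-pentamethyl-24-[(1S)-2,6,6-trimethylcyclohex-2-en-1-yl]tetracosa-13,17,21-trien-1-yne | CC1=CCCC(C)(C)[C@@H]1CC/C(C)=C/CC/C(C)=C/CC/C(C)=C/CC[C@@H](C)CCC[C@@H](C)CCCC#C | intermediate
20 | dimethyl[(1E,6R,10S,13E,17E,21E)-2,6,10,14,18,22-hexamethyl-24-[(1S)-2,6,6-trimethylcyclohex-2-en-1-yl]tetracosa-1,13,17,21-tetraen-1-yl]alumane | CC1=CCCC(C)(C)[C@@H]1CC/C(C)=C/CC/C(C)=C/CC/C(C)=C/CC[C@@H](C)CCC[C@@H](C)CCC/C(C)=C/[Al](C)C | intermediate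
21 | 2-methyl-3-[(2E,7R,11S,14E,18E,22E)-3,7,11,15,19,23-hexamethyl-25-[(1S)-2,6,6-trimethylcyclohex-2-en-1-yl]pentacosa-2,14,18,22-tetraen-1-yl]naphthalene-1,4-dione | CC1=CCCC(C)(C)[C@@H]1CC/C(C)=C/CC/C(C)=C/CC/C(C)=C/CC[C@@H](C)CCC[C@@H](C)CCC/C(C)=C/CC1=C(C)C(=O)c2ccccc2C1=O | target

**Totals and risks**

Total step count: 12. Longest linear sequence: 11 steps (steps 2–12, from 3); step 1 is a one-step side branch.

The three steps most likely to fail:

Step 11 (late monocyclisation). The cation at C27' may go on to a second ring with the C22' alkene, the olefin may end up exocyclic or tetrasubstituted instead of α, an internal alkene may be protonated, or the ee may be moderate. The isomers are all hydrocarbons and hard to separate. Fallback, setting out from 12 and coming back at 19: the ring is brought in as a resolved block instead of being made late. (S)-α-Cyclogeraniol F1, secured by lipase-catalysed kinetic resolution of racemic α-cyclogeraniol, is converted (CBr4, PPh3) into (6S)-6-(bromomethyl)-1,5,5-trimethylcyclohexene F2. Its Grignard reagent, the cyclogeranylmagnesium bromide F3, is coupled with 12 (Li2CuCl4, THF, −78 → 0 °C) to the ring-bearing dioxolane F4. Hydrolysis with 2 M HCl gives the ring-bearing methyl ketone F5, and the enol phosphate elimination used in step 10 then gives 19.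

Step 9 (allylbarium coupling). Active barium is capricious; α/γ scrambling, loss of (E)-geometry or Wurtz homocoupling would give inseparable isomers. Fallback, setting out from 13 and 12 and coming back at 15: a sulfone-stabilised carbanion replaces the organobarium. Chloride 13 and TolSO2Na in DMF give geranyl p-tolyl sulfone F6. Lithiation (n-BuLi, THF/HMPA, −78 °C) and alkylation with 12 give the C25'-sulfonylated pentaenyl dioxolane F7. Reductive desulfonylation with LiBHEt3 and PdCl2(dppp) (THF, 0 °C), which does not move the double bond, gives 15, and the acid hydrolysis of step 9 then leads to 16.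

Step 4 (double asymmetric hydrogenation). The allylic-alcohol alkene may be reduced with lower selectivity than the geranylacetone-type alkene, and the C11' epimer could not be removed later. Fallback, setting out from 5 and coming back at 6: C11' is set enzymatically and only the well-precedented alkene is left for iridium. MnO2 (CH2Cl2, rt) oxidises 5 to the (2E,6E)-dienal F8. An (S)-selective ene-reductase of the Old Yellow Enzyme family (NADPH recycling, buffer/MTBE) reduces the conjugated alkene to the (2S)-enal F9, which is reduced in the same pot (alcohol dehydrogenase or NaBH4) to the (2S,6E)-enol F10. Hydrogenation of the single remaining alkene under the conditions of step 4 gives 6.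

**Further compounds**

F1 | step 11 | (S)-α-cyclogeraniol, [(1S)-2,6,6-trimethylcyclohex-2-en-1-yl]methanol | CC1=CCCC(C)(C)[C@@H]1CO
F2 | step 11 | (6S)-6-(bromomethyl)-1,5,5-trimethylcyclohexene | CC1=CCCC(C)(C)[C@@H]1CBr
F3 | step 11 | {[(1S)-2,6,6-trimethylcyclohex-2-en-1-yl]methyl}magnesium bromide | CC1=CCCC(C)(C)[C@@H]1C[Mg]Br
F4 | step 11 | 2-methyl-2-[(4R,8S,11E,15E,19E)-4,8,12,16,20-pentamethyl-22-[(1S)-2,6,6-trimethylcyclohex-2-en-1-yl]docosa-11,15,19-trien-1-yl]-1,3-dioxolane | CC1=CCCC(C)(C)[C@@H]1CC/C(C)=C/CC/C(C)=C/CC/C(C)=C/CC[C@@H](C)CCC[C@@H](C)CCCC1(C)OCCO1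
F5 | step 11 | (6R,10S,13E,17E,21E)-6,10,14,18,22-pentamethyl-24-[(1S)-2,6,6-trimethylcyclohex-2-en-1-yl]tetracosa-13,17,21-trien-2-one | CC1=CCCC(C)(C)[C@@H]1CC/C(C)=C/CC/C(C)=C/CC/C(C)=C/CC[C@@H](C)CCC[C@@H](C)CCCC(C)=O
F6 | step 9 | geranyl p-tolyl sulfone, 1-{[(2E)-3,7-dimethylocta-2,6-dien-1-yl]sulfonyl}-4-methylbenzene | CC(C)=CCC/C(C)=C/CS(=O)(=O)c1ccc(C)cc1
F7 | step 9 | 2-methyl-2-[(4R,8S,11E,15E,19E,23E)-4,8,12,16,20,24,28-heptamethyl-22-(4-methylbenzenesulfonyl)nonacosa-11,15,19,23,27-pentaen-1-yl]-1,3-dioxolane (both epimers at C22) | CC(C)=CCC/C(C)=C/C(C/C(C)=C/CC/C(C)=C/CC/C(C)=C/CC[C@@H](C)CCC[C@@H](C)CCCC1(C)OCCO1)S(=O)(=O)c1ccc(C)cc1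
F8 | step 4 | (2E,6E)-2,6-dimethyl-9-(2-methyl-1,3-dioxolan-2-yl)nona-2,6-dienal | O=C/C(C)=C/CC/C(C)=C/CCC1(C)OCCO1
F9 | step 4 | (2S,6E)-2,6-dimethyl-9-(2-methyl-1,3-dioxolan-2-yl)non-6-enal | O=C[C@@H](C)CCC/C(C)=C/CCC1(C)OCCO1
F10 | step 4 | (2S,6E)-2,6-dimethyl-9-(2-methyl-1,3-dioxolan-2-yl)non-6-en-1-ol | OC[C@@H](C)CCC/C(C)=C/CCC1(C)OCCO1
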